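**Assumption:** the catalysts and ligands in steps 1 and 8 are used in the enantiomeric series that gives the configurations drawn (sense of induction to be confirmed on the first run), and compounds 1, 2, 11, 15, 16 and the named reagents are bought. The route is a design proposal; no step has been run.

## Retrosynthetic overview

1. Target ⇐ selective hydrogenation of the ring-B cyclooctadiene 27 ⇐ ring-closing metathesis of dienol 26 (eight-membered ring B closed last).
2. 26 ⇐ 1,2-addition of the Z-alkenyl metal from ring-A iodide 23 to the α-branched trans-hydrindanone 14; 14 ⇐ ketal-Claisen of hydrindanone 10 with (E)-crotyl alcohol.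
3. 10 (rings C/D) ⇐ dienone 7 by Li/NH3 then face-selective hydrogenation; 7 ⇐ Robinson-type aldol closure of ring C onto ring D.
4. Ring D with its quaternary methyl carbon ⇐ organocatalytic asymmetric Michael addition of 3-methylcyclopentane-1,2-dione to MVK; isopropyl via the diosphenol triflate (Negishi).
5. Ring A (23) ⇐ zirconocene enyne bicyclisation/iodination of (R)-3-methyloct-1-en-6-yne ⇐ Cu-catalysed asymmetric allylic alkylation. Ring order: D (present in 1) → C → A (separate branch) → B.

## Route

Step 1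
Reactants: 1 3-methylcyclopentane-1,2-dione (enol form 2-hydroxy-3-methylcyclopent-2-en-1-one); 2 but-3-en-2-one (MVK)
Product: 3 (S)-2-hydroxy-5-methyl-5-(3-oxobutyl)cyclopent-2-en-1-one
Conditions: 2 (1.05 equiv), quinidine-derived 9-amino(9-deoxy)epi-cinchona 3,5-(CF3)2C6H3-squaramide (10 mol%), PhMe, −20 °C
Reagents that add atoms: none
Why: Proposed new method: the quinuclidine deprotonates the acidic diosphenol, the squaramide N–H pair binds the two adjacent oxygens of the α-keto enolate while the ammonium N–H activates MVK, so the methyl-bearing enol carbon (its innate C-nucleophilic site) adds on one face and creates the all-carbon quaternary stereocentre; the closest known reaction type is the bifunctional cinchona (thio)urea/squaramide Michael addition of β-keto esters and 1,3-diones to vinyl ketones and of unsubstituted cyclic 1,2-diones to nitroalkenes, the new element being a 3-alkyl-1,2-dione donor that forms a quaternary centre with a β-unsubstituted vinyl ketone.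

Step 2
Reactants: 3 (S)-2-hydroxy-5-methyl-5-(3-oxobutyl)cyclopent-2-en-1-one
Product: 4 (S)-4-methyl-5-oxo-4-(3-oxobutyl)cyclopent-1-en-1-yl trifluoromethanesulfonate
Conditions: Tf2O, pyridine, CH2Cl2, −78 → 0 °C
Reagents that add atoms: triflic anhydride, O=S(=O)(OS(=O)(=O)C(F)(F)F)C(F)(F)F
Why: Enol triflate formation: only the acidic diosphenol OH is sulfonylated, while the side-chain methyl ketone and the quaternary centre are untouched.

Step 3
Reactants: 4 (S)-4-methyl-5-oxo-4-(3-oxobutyl)cyclopent-1-en-1-yl trifluoromethanesulfonate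
Product: 5 (S)-5-methyl-5-(3-oxobutyl)-2-(propan-2-yl)cyclopent-2-en-1-one
Conditions: i-PrZnBr (1.5 equiv), PdCl2(dppf) (5 mol%), THF, 50 °C
Reagents that add atoms: isopropylzinc bromide, CC(C)[Zn]Br
Why: Negishi coupling of an electron-poor α-triflyloxy enone, in which dppf suppresses β-hydride isomerisation of the secondary alkyl and the organozinc tolerates both ketones.

Step 4
Reactants: 5 (S)-5-methyl-5-(3-oxobutyl)-2-(propan-2-yl)cyclopent-2-en-1-one
Product: 7 (S)-7a-methyl-3-(propan-2-yl)-1,6,7,7a-tetrahydro-5H-inden-5-one, via aldol ketol 6 (not isolated)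
Conditions: KOH (0.3 equiv), MeOH, 60 °C
Reagents that add atoms: none
Why: Intramolecular aldol condensation (second stage of a Robinson annulation): the methyl-ketone enolate closes the six-membered ring C onto the ring carbonyl and dehydration gives the linearly conjugated dienone, with the quaternary centre unchanged.

Step 5
Reactants: 7 (S)-7a-methyl-3-(propan-2-yl)-1,6,7,7a-tetrahydro-5H-inden-5-one
Product: 9 (R)-7a-methyl-3-(propan-2-yl)-1,2,4,6,7,7a-hexahydro-5H-inden-5-one, via lithium dienolate 8 (not isolated)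
Conditions: Li (2.5 equiv), NH3(l)/THF, t-BuOH (1 equiv), −78 °C; then solid NH4Cl
Reagents that add atoms: none
Why: Dissolving-metal 1,6-reduction of a linear dienone followed by kinetic α-protonation of the dienolate gives the β,γ-enone with a tetrasubstituted C3=C3a alkene (as for steroidal 4,6-dien-3-ones → 5-en-3-ones); the C7a descriptor changes S→R by CIP priority only.

Step 6
Reactants: 9 (R)-7a-methyl-3-(propan-2-yl)-1,2,4,6,7,7a-hexahydro-5H-inden-5-one
Product: 10 (3R,3aS,7aR)-7a-methyl-3-(propan-2-yl)octahydro-5H-inden-5-one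
Conditions: H2 (50 bar), [Ir(cod)(PCy3)(py)]BArF (5 mol%), CH2Cl2, rt
Reagents that add atoms: none
Why: Syn hydrogenation with a Crabtree-type catalyst from the face opposite the axial angular methyl (the face preference of Δ5-steroids → 5α) sets C3a–H and C3–H cis to each other and trans to the methyl, giving the trans-hydrindane with isopropyl cis to the angular methyl.

Step 7
Reactants: 10 (3R,3aS,7aR)-7a-methyl-3-(propan-2-yl)octahydro-5H-inden-5-one; 11 (E)-but-2-en-1-ol
Product: 14 (3R,3aS,6R,7aR)-6-[(2S)-but-3-en-2-yl]-7a-methyl-3-(propan-2-yl)octahydro-5H-inden-5-one, via dimethyl ketal 12 (not isolated), via crotyl enol ether 13 (not isolated)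
Conditions: HC(OMe)3, MeOH, p-TsOH (cat.), rt; concentrate; then 11 (5 equiv), EtCO2H (cat.), xylene, 140 °C, MeOH distilled off
Reagents that add atoms: none
Why: Ketal exchange/elimination gives the more stable Δ5(6) enol ether (away from the trans ring fusion), and its Claisen rearrangement through a chair transition state on the face anti to the axial C7a methyl sets C6 (R, equatorial) and, from the E-crotyl geometry, the side-chain methyl centre (S).

Step 8
Reactants: 15 5-bromopent-2-yne; 16 (E)-1-bromobut-2-ene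
Product: 18 (R)-3-methyloct-1-en-6-yne, via Grignard reagent 17 (not isolated)
Conditions: 15, Mg, Et2O; then 16, CuBr·SMe2 (2 mol%), Taniaphos (2.4 mol%), CH2Cl2, −78 °C
Reagents that add atoms: none
Why: Cu-catalysed asymmetric allylic alkylation (SN2′) of a Grignard reagent, in which the chiral Cu–diphosphine catalyst gives the branched product and sets the allylic methyl stereocentre (R).

Step 9
Reactants: 18 (R)-3-methyloct-1-en-6-yne
Product: 20 (1Z,2S,3R)-1-(1-iodoethylidene)-2-(iodomethyl)-3-methylcyclopentane, via zirconacycle 19 (not isolated)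
Conditions: Cp2ZrCl2, n-BuLi (2 equiv), THF, −78 °C → rt; then I2 (2.2 equiv), −78 → 0 °C
Reagents that add atoms: iodine, II
Why: Negishi zirconocene enyne bicyclisation is a syn carbometalation that places Zr on the methyl-bearing alkene carbon cis to the new ring bond, with the allylic methyl exo (trans to CH2Zr) setting C2 (S); iodinolysis of both C–Zr bonds retains the alkene geometry.

Step 10
Reactants: 20 (1Z,2S,3R)-1-(1-iodoethylidene)-2-(iodomethyl)-3-methylcyclopentane
Product: 21 {[(1S,2Z,5R)-2-(1-iodoethylidene)-5-methylcyclopentyl]methyl}triphenylphosphonium iodide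
Conditions: PPh3 (1.2 equiv), MeCN, 80 °C
Reagents that add atoms: triphenylphosphine, c1ccc(cc1)P(c1ccccc1)c1ccccc1
Why: SN2 quaternisation occurs only at the primary alkyl iodide, the alkenyl iodide being inert.

Step 11
Reactants: 21 {[(1S,2Z,5R)-2-(1-iodoethylidene)-5-methylcyclopentyl]methyl}triphenylphosphonium iodide
Product: 23 (1Z,2S,3R)-2-ethenyl-1-(1-iodoethylidene)-3-methylcyclopentane, via phosphonium ylide 22 (not isolated)
Conditions: NaHMDS, THF, −78 → 0 °C; then HCHO (from cracked paraformaldehyde), → rt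
Reagents that add atoms: formaldehyde, C=O
Why: Wittig methylenation of the non-stabilised ylide with formaldehyde gives the vinyl group; the amide base does not exchange the alkenyl iodide and no stereocentre is touched.

Step 12
Reactants: 23 (1Z,2S,3R)-2-ethenyl-1-(1-iodoethylidene)-3-methylcyclopentane; 14 (3R,3aS,6R,7aR)-6-[(2S)-but-3-en-2-yl]-7a-methyl-3-(propan-2-yl)octahydro-5H-inden-5-one
Product: 26 (3R,3aS,5R,6R,7aR)-6-[(2S)-but-3-en-2-yl]-5-{(1Z)-1-[(2S,3R)-2-ethenyl-3-methylcyclopentylidene]ethyl}-7a-methyl-3-(propan-2-yl)octahydro-1H-inden-5-ol, via alkenyllithium 24 (not isolated), via alkenylcerium dichloride 25 (not isolated)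
Conditions: 23, t-BuLi (2.05 equiv), Et2O, −78 °C; CeCl3 (1.2 equiv), THF, −78 °C; then 14, −78 → −20 °C; aq. NH4Cl
Reagents that add atoms: none
Why: Iodine–lithium exchange with retention of alkene geometry, transmetalation to the weakly basic organocerium and 1,2-addition to the cyclohexanone from the equatorial direction (trans to the equatorial C6 substituent) give the axial tertiary alcohol (5R).

Step 13
Reactants: 26 (dienol from step 12)
Product: 27 ring-B cyclooctadiene: the target carrying an additional cis C=C between the two adjacent ring-B CH2 carbons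
Conditions: Grubbs II (10 mol%), PhMe (2 mM), 80 °C
Reagents that add atoms: none
Why: Ring-closing metathesis of the two terminal vinyl groups, held close by the Z-tetrasubstituted alkene and the trans-diequatorial substituents on ring C, closes the eight-membered ring as the cis-alkene without touching the tetrasubstituted alkene or the tertiary alcohol.

Step 14
Reactants: 27 ring-B cyclooctadiene
Product: 28 target
Conditions: H2 (1 atm), RhCl(PPh3)3 (10 mol%), PhH/EtOH, rt
Reagents that add atoms: none
Why: Wilkinson hydrogenation reduces only the cis-disubstituted alkene, leaves the tetrasubstituted alkene and allylic alcohol intact and creates no stereocentre.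

## Compound list

1 | 3-methylcyclopentane-1,2-dione (enol form 2-hydroxy-3-methylcyclopent-2-en-1-one) | CC1=C(O)C(=O)CC1 | starting material
2 | but-3-en-2-one (methyl vinyl ketone) | CC(=O)C=C | starting material
3 | (S)-2-hydroxy-5-methyl-5-(3-oxobutyl)cyclopent-2-en-1-one | CC(=O)CC[C@@]1(C)CC=C(O)C1=O | intermediate
4 | (S)-4-methyl-5-oxo-4-(3-oxobutyl)cyclopent-1-en-1-yl trifluoromethanesulfonate | CC(=O)CC[C@@]1(C)CC=C(OS(=O)(=O)C(F)(F)F)C1=O | intermediate
5 | (S)-5-methyl-5-(3-oxobutyl)-2-(propan-2-yl)cyclopent-2-en-1-one | CC(=O)CC[C@@]1(C)CC=C(C(C)C)C1=O | intermediate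
6 | (3aR,7aS)-3a-hydroxy-7a-methyl-3-(propan-2-yl)-1,3a,4,6,7,7a-hexahydro-5H-inden-5-one (aldol ketol, OH cis to methyl) | O=C1CC[C@@]2(C)CC=C(C(C)C)[C@@]2(O)C1 | intermediate
7 | (S)-7a-methyl-3-(propan-2-yl)-1,6,7,7a-tetrahydro-5H-inden-5-one | O=C1CC[C@@]2(C)CC=C(C(C)C)C2=C1 | intermediate
8 | lithium (7aR)-7a-methyl-3-(propan-2-yl)-2,6,7,7a-tetrahydro-1H-inden-5-olate (dienolate) | [Li+].[O-]C1CC[C@@]2(C)CCC(C(C)C)=C2C=1 | intermediate
9 | (R)-7a-methyl-3-(propan-2-yl)-1,2,4,6,7,7a-hexahydro-5H-inden-5-one | O=C1CC[C@@]2(C)CCC(C(C)C)=C2C1 | intermediate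
10 | (3R,3aS,7aR)-7a-methyl-3-(propan-2-yl)octahydro-5H-inden-5-one | O=C1CC[C@@]2(C)CC[C@H](C(C)C)[C@@H]2C1 | intermediate
11 | (E)-but-2-en-1-ol | C/C=C/CO | starting material
12 | (3R,3aS,7aR)-5,5-dimethoxy-7a-methyl-3-(propan-2-yl)octahydro-1H-indene | COC1(OC)CC[C@@]2(C)CC[C@H](C(C)C)[C@@H]2C1 | intermediate
13 | (3R,3aS,7aR)-5-[(E)-but-2-enyloxy]-7a-methyl-3-(propan-2-yl)-2,3,3a,4,7,7a-hexahydro-1H-indene | C/C=C/COC1=CC[C@@]2(C)CC[C@H](C(C)C)[C@@H]2C1 | intermediate
14 | (3R,3aS,6R,7aR)-6-[(2S)-but-3-en-2-yl]-7a-methyl-3-(propan-2-yl)octahydro-5H-inden-5-one | C=C[C@H](C)[C@H]1C[C@@]2(C)CC[C@H](C(C)C)[C@@H]2CC1=O | intermediate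
15 | 5-bromopent-2-yne | CC#CCCBr | starting material
16 | (E)-1-bromobut-2-ene | C/C=C/CBr | starting material
17 | pent-3-yn-1-ylmagnesium bromide | CC#CCC[Mg]Br | intermediate
18 | (R)-3-methyloct-1-en-6-yne | CC#CCC[C@@H](C)C=C | intermediate
19 | zirconocene metallacycle: Cp2Zr bridging the methyl-bearing alkenyl carbon and the CH2 on C2 of the (2S,3R)-3-methylcyclopentylidene ring | C/C1=C2\CC[C@@H](C)[C@@H]2C[Zr+2]1.[cH-]1cccc1.[cH-]1cccc1 | intermediate
20 | (1Z,2S,3R)-1-(1-iodoethylidene)-2-(iodomethyl)-3-methylcyclopentane | I/C(C)=C1/CC[C@@H](C)[C@@H]1CI | intermediate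
21 | {[(1S,2Z,5R)-2-(1-iodoethylidene)-5-methylcyclopentyl]methyl}triphenylphosphonium iodide | I/C(C)=C1/CC[C@@H](C)[C@@H]1C[P+](c1ccccc1)(c1ccccc1)c1ccccc1.[I-] | intermediate
22 | {[(1S,2Z,5R)-2-(1-iodoethylidene)-5-methylcyclopentyl]methylidene}triphenylphosphorane | I/C(C)=C1/CC[C@@H](C)[C@@H]1C=P(c1ccccc1)(c1ccccc1)c1ccccc1 | intermediate
23 | (1Z,2S,3R)-2-ethenyl-1-(1-iodoethylidene)-3-methylcyclopentane | I/C(C)=C1/CC[C@@H](C)[C@@H]1C=C | intermediate
24 | alkenyllithium from 23 (Li in place of I, geometry retained) | [Li]/C(C)=C1/CC[C@@H](C)[C@@H]1C=C | intermediate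
25 | alkenylcerium dichloride from 24 | Cl[Ce](Cl)/C(C)=C1/CC[C@@H](C)[C@@H]1C=C | intermediate
26 | (3R,3aS,5R,6R,7aR)-6-[(2S)-but-3-en-2-yl]-5-{(1Z)-1-[(2S,3R)-2-ethenyl-3-methylcyclopentylidene]ethyl}-7a-methyl-3-(propan-2-yl)octahydro-1H-inden-5-ol | C=C[C@H](C)[C@H]1C[C@@]2(C)CC[C@H](C(C)C)[C@@H]2C[C@]1(O)/C(C)=C3/CC[C@@H](C)[C@@H]3C=C | intermediate
27 | ring-B cyclooctadiene (the target with an extra cis C=C between the two ring-B CH2 carbons) | C/C1=C2\CC[C@@H](C)[C@@H]2/C=C\[C@H](C)[C@H]2C[C@@]3(C)CC[C@H](C(C)C)[C@@H]3C[C@]12O | intermediate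
28 | target | C/C1=C2\CC[C@@H](C)[C@@H]2CC[C@H](C)[C@H]2C[C@@]3(C)CC[C@H](C(C)C)[C@@H]3C[C@]12O | target

## Step count and risks

Total steps: 14. Longest linear sequence: 10 (steps 1–7, then 12–14).

**Step 1 (the proposed new Michael addition).** Possible failures are low enantioselectivity, a second Michael addition at the new enol carbon of 3, or Michael–aldol closure to a bicyclo[3.2.1]octane. The fallback uses known chemistry, sets out from 2 and comes back at 3. MVK is converted with HBr and ethylene glycol into the bromo ketal 2-(2-bromoethyl)-2-methyl-1,3-dioxolane F1. Its Grignard reagent [2-(2-methyl-1,3-dioxolan-2-yl)ethyl]magnesium bromide F2 is added to 3-methylcyclopent-2-en-1-one under Cu/chiral NHC catalysis (asymmetric conjugate addition forming the quaternary centre), and the enolate is trapped with TMSCl as the silyl enol ether F3. Rubottom oxidation with m-CPBA gives the α-silyloxy ketone F4, and K2CO3/MeOH then gives the acyloin F5. Dess–Martin oxidation gives the ketal-protected diosphenol F6, and aqueous HCl/THF removes the ketal to give 3.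

**Step 6 (hydrogenation of the hindered tetrasubstituted alkene).** It may not reduce, or may isomerise into conjugation and scramble C3. The fallback sets out from 9 and comes back at 10. L-Selectride reduces the ketone by equatorial attack to the axial homoallylic alcohol F7. Crabtree's catalyst at 1 atm H2 then delivers hydrogen from the hydroxyl-bearing face (hydroxyl-directed hydrogenation) to give the saturated alcohol F8. Dess–Martin oxidation returns 10.

**Step 12 (addition of the tetrasubstituted alkenyl metal to the α-branched ketone).** Enolisation of 14 or simple non-addition is possible. The fallback reverses the order of bond formation, sets out from 14 and 23 and comes back at 28. Cross-metathesis (Hoveyda–Grubbs II) joins the two vinyl groups to the E-alkene iodo ketone F9. Diimide (TsNHNH2, NaOAc) reduces only this disubstituted alkene to the saturated iodo ketone F10. An intramolecular Nozaki–Hiyama–Kishi reaction (CrCl2, NiCl2 cat., DMSO) then closes ring B by alkenylchromium addition to the ketone and gives 28 directly.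

## Further compounds

F1 | step 1 | 2-(2-bromoethyl)-2-methyl-1,3-dioxolane | CC1(CCBr)OCCO1
F2 | step 1 | [2-(2-methyl-1,3-dioxolan-2-yl)ethyl]magnesium bromide | CC1(CC[Mg]Br)OCCO1
F3 | step 1 | (R)-trimethyl({3-methyl-3-[2-(2-methyl-1,3-dioxolan-2-yl)ethyl]cyclopent-1-en-1-yl}oxy)silane | CC1(OCCO1)CC[C@@]2(C)CCC(O[Si](C)(C)C)=C2
F4 | step 1 | (2R,3R)-3-methyl-3-[2-(2-methyl-1,3-dioxolan-2-yl)ethyl]-2-[(trimethylsilyl)oxy]cyclopentan-1-one | CC1(OCCO1)CC[C@@]2(C)CCC(=O)[C@@H]2O[Si](C)(C)C
F5 | step 1 | (2R,3R)-2-hydroxy-3-methyl-3-[2-(2-methyl-1,3-dioxolan-2-yl)ethyl]cyclopentan-1-one | CC1(OCCO1)CC[C@@]2(C)CCC(=O)[C@@H]2O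
F6 | step 1 | (S)-2-hydroxy-5-methyl-5-[2-(2-methyl-1,3-dioxolan-2-yl)ethyl]cyclopent-2-en-1-one | CC1(OCCO1)CC[C@@]2(C)CC=C(O)C2=O
F7 | step 6 | (5S,7aR)-7a-methyl-3-(propan-2-yl)-2,4,5,6,7,7a-hexahydro-1H-inden-5-ol | O[C@H]1CC[C@@]2(C)CCC(C(C)C)=C2C1
F8 | step 6 | (3R,3aS,5S,7aR)-7a-methyl-3-(propan-2-yl)octahydro-1H-inden-5-ol | O[C@H]1CC[C@@]2(C)CC[C@H](C(C)C)[C@@H]2C1
F9 | step 12 | cross-metathesis product: 14 and 23 joined through an E-CH=CH link between the side-chain methyl carbon and ring-A C2 | I/C(C)=C1/CC[C@@H](C)[C@@H]1/C=C/[C@H](C)[C@H]1C[C@@]2(C)CC[C@H](C(C)C)[C@@H]2CC1=O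
F10 | step 12 | saturated iodo ketone (F9 with the CH=CH link reduced to CH2CH2) | I/C(C)=C1/CC[C@@H](C)[C@@H]1CC[C@H](C)[C@H]1C[C@@]2(C)CC[C@H](C(C)C)[C@@H]2CC1=O
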